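## Retrosynthetic overview

- Numbering: tetronic ring O1–C5; side chain C1′ (ylidene CH) to C13′ (CH2 on the furan); stereocentres C2′ and C6′.
- The tetronic acid ring is formed last: C5=C1′ by a cis-selective phosphonate olefination of the C1′ aldehyde, then C3–C4 by Dieckmann closure in the same flask.
- C8′–C9′ comes from a Suzuki coupling of an (E)-alkenylboronate with a (Z)-vinyl iodide; the iodide is built from 3-bromofuran (furan ring bought), oxetane and propyne.
- C3′–C4′ comes from an anodic mixed Kolbe coupling of two carboxylic acids. This joins the two bought stereocentres: C6′ from (R)-β-citronellene and C2′ from the (R)-methylsuccinic half-ester.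

Assumption: (R)-β-citronellene and (3R)-4-methoxy-3-methyl-4-oxobutanoic acid (the catalogue 1-methyl half-ester of (R)-methylsuccinic acid) are bought as single enantiomers.

## Route

Step 1
Reactants: 1 (R)-β-citronellene, (3R)-3,7-dimethylocta-1,6-diene
Product: 3 (4R)-4-methylhex-5-enoic acid, via (4R)-4-methylhex-5-enal 2 (not isolated)
Conditions: O3 (1.0 equiv, Sudan Red 7B end point), CH2Cl2, −78 °C; Me2S; crude 2, NaClO2, NaH2PO4, 2-methylbut-2-ene, t-BuOH/H2O, 0 °C → rt
Reagents that add atoms: ozone, [O-][O+]=O; sodium chlorite, [Na+].[O-]Cl=O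
Why: Chemoselective ozonolysis cleaves the electron-rich trisubstituted alkene much faster than the vinyl group, and Pinnick oxidation turns the crude aldehyde into the acid without touching the alkene or the C4 stereocentre bought in 1.

Step 2
Reactants: 3 (4R)-4-methylhex-5-enoic acid; 4 (3R)-4-methoxy-3-methyl-4-oxobutanoic acid
Product: 5 methyl (2R,6R)-2,6-dimethyloct-7-enoate
Conditions: undivided cell, Pt anode, Pt cathode, 3 (3 equiv), 4 (1 equiv), NaOMe (5 mol % of total acid), MeOH, 0.2 A cm−2, 15–20 °C, until pH 8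
Reagents that add atoms: none
Why: Mixed Kolbe (Brown–Walker) electrolysis: anodic decarboxylation gives the primary radicals CH2=CH–CH(CH3)–CH2–CH2• and •CH2–CH(CH3)–CO2Me, which couple to the new C3–C4 bond; both stereocentres are remote from the radical carbons and pass through unchanged, and the hydrocarbon and diester homodimers separate by polarity.

Step 3
Reactants: 5 methyl (2R,6R)-2,6-dimethyloct-7-enoate; 6 vinylboronic acid pinacol ester (2-ethenyl-4,4,5,5-tetramethyl-1,3,2-dioxaborolane)
Product: 7 methyl (2R,6R,7E)-2,6-dimethyl-8-(4,4,5,5-tetramethyl-1,3,2-dioxaborolan-2-yl)oct-7-enoate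
Conditions: 6 (3 equiv), second-generation Hoveyda–Grubbs catalyst RuCl2(H2IMes)(=CH–C6H4-2-O-i-Pr) (5 mol %), CH2Cl2, 40 °C
Reagents that add atoms: none
Why: Olefin cross-metathesis of a terminal alkene with the vinylboronate gives the (E)-alkenylboronate (the allylic methyl branch enforces E) and does not touch C6.

Step 4
Reactants: 8 3-bromofuran; 9 oxetane
Product: 11 3-(furan-3-yl)propan-1-ol, via furan-3-yllithium 10 (not isolated)
Conditions: n-BuLi, THF, −78 °C; 9, BF3·OEt2, −78 °C; aq NaHCO3
Reagents that add atoms: none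
Why: Bromine–lithium exchange gives furan-3-yllithium, which is stable at −78 °C and opens BF3-activated oxetane by SN2 ring opening to the three-carbon alcohol.

Step 5
Reactants: 11 3-(furan-3-yl)propan-1-ol
Product: 12 3-(3-bromopropyl)furan
Conditions: CBr4, PPh3, CH2Cl2, 0 °C
Reagents that add atoms: carbon tetrabromide, BrC(Br)(Br)Br
Why: The Appel reaction brominates the primary alcohol under neutral conditions that the furan tolerates.

Step 6
Reactants: 12 3-(3-bromopropyl)furan; 13 propyne
Product: 17 3-[(4Z)-5-iodo-4-methylpent-4-en-1-yl]furan, via 3-(furan-3-yl)propylmagnesium bromide 14 (not isolated), via 3-(furan-3-yl)propylcopper 15 (not isolated), via [(1Z)-5-(furan-3-yl)-2-methylpent-1-en-1-yl]copper 16 (not isolated)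
Conditions: Mg, Et2O, reflux; CuBr·SMe2, Et2O/Me2S, −45 °C; 13 (3 equiv), −25 °C; I2, THF, −60 → 0 °C; aq Na2S2O3
Reagents that add atoms: iodine, II
Why: Normant carbocupration adds the alkylcopper syn across propyne with copper on the terminal carbon, and iodinolysis with retention gives the (Z)-vinyl iodide with iodine cis to the furylpropyl chain.

Step 7
Reactants: 7 methyl (2R,6R,7E)-2,6-dimethyl-8-(4,4,5,5-tetramethyl-1,3,2-dioxaborolan-2-yl)oct-7-enoate; 17 3-[(4Z)-5-iodo-4-methylpent-4-en-1-yl]furan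
Product: 18 methyl (2R,6R,7E,9Z)-13-(furan-3-yl)-2,6,10-trimethyltrideca-7,9-dienoate
Conditions: Pd(dppf)Cl2 (5 mol %), K3PO4 (3 equiv), DMF/H2O 10:1, 45 °C, degassed, dark
Reagents that add atoms: none
Why: Suzuki–Miyaura alkenyl–alkenyl coupling proceeds with retention at both partners to give the (7E,9Z)-diene, and K3PO4 leaves the methyl ester and its α-stereocentre alone.

Step 8
Reactants: 18 methyl (2R,6R,7E,9Z)-13-(furan-3-yl)-2,6,10-trimethyltrideca-7,9-dienoate
Product: 19 (2R,6R,7E,9Z)-13-(furan-3-yl)-2,6,10-trimethyltrideca-7,9-dienal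
Conditions: i-Bu2AlH (1.1 equiv), CH2Cl2, −78 °C; MeOH, −78 °C; aq potassium sodium tartrate; used at once
Reagents that add atoms: none
Why: The i-Bu2AlH half-reduction stops at the tetrahedral aluminium hemiacetal at −78 °C and releases the aldehyde only on cold work-up, so the α-stereocentre C2 is not epimerised.

Step 9
Reactants: 20 methyl 2-[bis(2,2,2-trifluoroethoxy)phosphoryl]acetate
Product: 21 methyl 2-[bis(2,2,2-trifluoroethoxy)phosphoryl]-2-diazoacetate
Conditions: 4-acetamidobenzenesulfonyl azide, DBU, MeCN, 0 °C → rt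
Reagents that add atoms: 4-acetamidobenzenesulfonyl azide, CC(=O)Nc1ccc(cc1)S(=O)(=O)N=[N+]=[N-]
Why: Regitz diazo transfer to the doubly activated methylene of the phosphonoacetate.

Step 10
Reactants: 21 methyl 2-[bis(2,2,2-trifluoroethoxy)phosphoryl]-2-diazoacetate; 22 propanoic acid
Product: 23 methyl 2-[bis(2,2,2-trifluoroethoxy)phosphoryl]-2-(propanoyloxy)acetate (racemic)
Conditions: Rh2(OAc)4 (1 mol %), 22 (3 equiv), toluene, 80 °C
Reagents that add atoms: none
Why: The rhodium carbenoid inserts into the carboxylic O–H bond (O–H insertion), as is established for diazophosphonoacetates; the stereocentre formed is destroyed in step 11.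

Step 11
Reactants: 19 (2R,6R,7E,9Z)-13-(furan-3-yl)-2,6,10-trimethyltrideca-7,9-dienal; 23 methyl 2-[bis(2,2,2-trifluoroethoxy)phosphoryl]-2-(propanoyloxy)acetate
Product: 25 (5E)-5-[(2R,6R,7E,9Z)-13-(furan-3-yl)-2,6,10-trimethyltrideca-7,9-dien-1-ylidene]-4-hydroxy-3-methylfuran-2(5H)-one, via methyl (2E,4R,8R,9E,11Z)-15-(furan-3-yl)-4,8,12-trimethyl-2-(propanoyloxy)pentadeca-2,9,11-trienoate 24 (not isolated)
Conditions: 23 (1.3 equiv), KN(SiMe3)2 (1.25 equiv), 18-crown-6, THF, −78 °C; 19, −78 °C; then LiN(SiMe3)2 (2.5 equiv), −78 → −20 °C; 0.5 M HCl to pH 3, 0 °C; dark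
Reagents that add atoms: none
Why: Proposed new method: the potassium anion of 23 carries the electron-poor bis(trifluoroethyl) phosphonate of a Still–Gennari reagent, so addition to 19 is irreversible and the kinetic adduct collapses quickly to enol ester 24 with the aldehyde substituent cis to CO2Me, i.e. (2E); LiN(SiMe3)2 then deprotonates the propanoyl CH2 (the tertiary γ-H lies in the alkene plane through allylic strain and is not removed) and the enolate closes onto the neighbouring methyl ester (5-exo-trig Lacey–Dieckmann condensation) to the tetronate, which keeps the geometry of 24 so that the chain ends cis to C4–OH (5E); the closest known reaction types are the Still–Gennari olefination with α-substituted bis(trifluoroethyl)phosphonoacetates and the Dieckmann cyclisation of α-(acyloxy)acrylates used for pulvinones, which have not been combined or run with an α-acyloxy phosphonate of this kind.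

## Compound list

1 | (R)-β-citronellene, (3R)-3,7-dimethylocta-1,6-diene | C=C[C@H](C)CCC=C(C)C | starting material
2 | (4R)-4-methylhex-5-enal | C=C[C@H](C)CCC=O | intermediate
3 | (4R)-4-methylhex-5-enoic acid | C=C[C@H](C)CCC(=O)O | intermediate
4 | (3R)-4-methoxy-3-methyl-4-oxobutanoic acid (1-methyl hydrogen (R)-2-methylsuccinate) | COC(=O)[C@H](C)CC(=O)O | starting material
5 | methyl (2R,6R)-2,6-dimethyloct-7-enoate | COC(=O)[C@H](C)CCC[C@@H](C)C=C | intermediate
6 | vinylboronic acid pinacol ester, 2-ethenyl-4,4,5,5-tetramethyl-1,3,2-dioxaborolane | C=CB1OC(C)(C)C(C)(C)O1 | starting material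
7 | methyl (2R,6R,7E)-2,6-dimethyl-8-(4,4,5,5-tetramethyl-1,3,2-dioxaborolan-2-yl)oct-7-enoate | COC(=O)[C@H](C)CCC[C@@H](C)/C=C/B1OC(C)(C)C(C)(C)O1 | intermediate
8 | 3-bromofuran | Brc1ccoc1 | starting material
9 | oxetane | C1COC1 | starting material
10 | furan-3-yllithium | [Li]c1ccoc1 | intermediate
11 | 3-(furan-3-yl)propan-1-ol | OCCCc1ccoc1 | intermediate
12 | 3-(3-bromopropyl)furan | BrCCCc1ccoc1 | intermediate
13 | propyne | CC#C | starting material
14 | 3-(furan-3-yl)propylmagnesium bromide | Br[Mg]CCCc1ccoc1 | intermediate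
15 | 3-(furan-3-yl)propylcopper (as its MgBr2 complex) | [Cu]CCCc1ccoc1 | intermediate
16 | [(1Z)-5-(furan-3-yl)-2-methylpent-1-en-1-yl]copper | [Cu]/C=C(/C)CCCc1ccoc1 | intermediate
17 | 3-[(4Z)-5-iodo-4-methylpent-4-en-1-yl]furan | I/C=C(/C)CCCc1ccoc1 | intermediate
18 | methyl (2R,6R,7E,9Z)-13-(furan-3-yl)-2,6,10-trimethyltrideca-7,9-dienoate | COC(=O)[C@H](C)CCC[C@@H](C)/C=C/C=C(/C)CCCc1ccoc1 | intermediate
19 | (2R,6R,7E,9Z)-13-(furan-3-yl)-2,6,10-trimethyltrideca-7,9-dienal | O=C[C@H](C)CCC[C@@H](C)/C=C/C=C(/C)CCCc1ccoc1 | intermediate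
20 | methyl 2-[bis(2,2,2-trifluoroethoxy)phosphoryl]acetate | COC(=O)CP(=O)(OCC(F)(F)F)OCC(F)(F)F | starting material
21 | methyl 2-[bis(2,2,2-trifluoroethoxy)phosphoryl]-2-diazoacetate | COC(=O)C(=[N+]=[N-])P(=O)(OCC(F)(F)F)OCC(F)(F)F | intermediate
22 | propanoic acid | CCC(=O)O | starting material
23 | methyl 2-[bis(2,2,2-trifluoroethoxy)phosphoryl]-2-(propanoyloxy)acetate (racemic) | CCC(=O)OC(C(=O)OC)P(=O)(OCC(F)(F)F)OCC(F)(F)F | intermediate
24 | methyl (2E,4R,8R,9E,11Z)-15-(furan-3-yl)-4,8,12-trimethyl-2-(propanoyloxy)pentadeca-2,9,11-trienoate | COC(=O)/C(OC(=O)CC)=C\[C@H](C)CCC[C@@H](C)/C=C/C=C(/C)CCCc1ccoc1 | intermediate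
25 | (5E)-5-[(2R,6R,7E,9Z)-13-(furan-3-yl)-2,6,10-trimethyltrideca-7,9-dien-1-ylidene]-4-hydroxy-3-methylfuran-2(5H)-one | CC1=C(O)/C(=C\[C@H](C)CCC[C@@H](C)/C=C/C=C(/C)CCCc2ccoc2)OC1=O | target

## Step count and risks

Total step count: 11 (steps 9 and 10 prepare reagent 23).
Longest linear sequence: 6 (steps 1, 2, 3, 7, 8, 11; the branch 4, 5, 6, 7, 8, 11 is equally long).

The three steps most likely to fail:

**Step 2 (mixed Kolbe coupling).** The cross product is formed statistically beside both homodimers, and the anode may passivate or the radicals may add to the terminal alkene. The fallback sets out from 3 and comes back at 5 by a nickel-catalysed decarboxylative alkyl–alkyl coupling. Acid 3 is esterified with N-hydroxyphthalimide and N,N′-diisopropylcarbodiimide (DMAP cat., CH2Cl2) to the redox-active ester 1,3-dioxoisoindolin-2-yl (4R)-4-methylhex-5-enoate F1. The bought bromide of the (R)-Roche ester, methyl (2S)-3-bromo-2-methylpropanoate F2, is treated with Zn dust and LiCl in THF at 50 °C to give [(2S)-3-methoxy-2-methyl-3-oxopropyl]zinc bromide F3. F1 and F3 are then coupled with NiCl2·glyme and 4,4′-di-tert-butyl-2,2′-bipyridine in THF/DMF at room temperature to give 5.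

**Step 8 (half-reduction).** Over-reduction to the alcohol or epimerisation of the α-methyl aldehyde is possible. The fallback sets out from 18 and comes back at 19 by full reduction and re-oxidation. LiAlH4 in Et2O at 0 °C gives (2R,6R,7E,9Z)-13-(furan-3-yl)-2,6,10-trimethyltrideca-7,9-dien-1-ol F4, which Dess–Martin periodinane with NaHCO3 in CH2Cl2 at 0 °C oxidises to 19.

**Step 11 (the proposed new step).** The cis-selectivity of the olefination with the α-acyloxy phosphonate is unproven. The enol ester enolate may also fragment to a ketene instead of cyclising, and the (5E)-geometry may erode under base. The fallback sets out from 19 and comes back at 25 by the known tetronate aldol–dehydration–demethylation sequence: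

- 4-Methoxy-3-methylfuran-2(5H)-one F5 is deprotonated at C5 with LiN(i-Pr)2 in THF at −78 °C and added to 19. This gives the aldol 5-[(2R,6R,7E,9Z)-13-(furan-3-yl)-1-hydroxy-2,6,10-trimethyltrideca-7,9-dien-1-yl]-4-methoxy-3-methylfuran-2(5H)-one F6 as a mixture at the two new centres.
- MsCl and Et3N give (2R,6R,7E,9Z)-13-(furan-3-yl)-1-(3-methoxy-4-methyl-5-oxo-2,5-dihydrofuran-2-yl)-2,6,10-trimethyltrideca-7,9-dien-1-yl methanesulfonate F7.
- DBU eliminates F7 to the 5-ylidene methyl tetronates as a Z/E mixture. The (5E)-isomer, (5E)-5-[(2R,6R,7E,9Z)-13-(furan-3-yl)-2,6,10-trimethyltrideca-7,9-dien-1-ylidene]-4-methoxy-3-methylfuran-2(5H)-one F8, is separated by HPLC.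
- n-PrSNa in DMF followed by acidification cleaves the methyl ether to 25.

Every operation in this fallback is precedented, but the E isomer is the minor product of the elimination, so it costs material.

## Further compounds

F1 | step 2 | 1,3-dioxoisoindolin-2-yl (4R)-4-methylhex-5-enoate | C=C[C@H](C)CCC(=O)ON1C(=O)c2ccccc2C1=O
F2 | step 2 | methyl (2S)-3-bromo-2-methylpropanoate | COC(=O)[C@H](C)CBr
F3 | step 2 | [(2S)-3-methoxy-2-methyl-3-oxopropyl]zinc bromide | COC(=O)[C@H](C)C[Zn]Br
F4 | step 8 | (2R,6R,7E,9Z)-13-(furan-3-yl)-2,6,10-trimethyltrideca-7,9-dien-1-ol | OC[C@H](C)CCC[C@@H](C)/C=C/C=C(/C)CCCc1ccoc1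
F5 | step 11 | 4-methoxy-3-methylfuran-2(5H)-one | COC1=C(C)C(=O)OC1
F6 | step 11 | 5-[(2R,6R,7E,9Z)-13-(furan-3-yl)-1-hydroxy-2,6,10-trimethyltrideca-7,9-dien-1-yl]-4-methoxy-3-methylfuran-2(5H)-one (mixture at C5 and C1′) | COC1=C(C)C(=O)OC1C(O)[C@H](C)CCC[C@@H](C)/C=C/C=C(/C)CCCc2ccoc2
F7 | step 11 | (2R,6R,7E,9Z)-13-(furan-3-yl)-1-(3-methoxy-4-methyl-5-oxo-2,5-dihydrofuran-2-yl)-2,6,10-trimethyltrideca-7,9-dien-1-yl methanesulfonate (mixture at the two carbinol-derived centres) | COC1=C(C)C(=O)OC1C(OS(C)(=O)=O)[C@H](C)CCC[C@@H](C)/C=C/C=C(/C)CCCc2ccoc2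
F8 | step 11 | (5E)-5-[(2R,6R,7E,9Z)-13-(furan-3-yl)-2,6,10-trimethyltrideca-7,9-dien-1-ylidene]-4-methoxy-3-methylfuran-2(5H)-one | CC1=C(OC)/C(=C\[C@H](C)CCC[C@@H](C)/C=C/C=C(/C)CCCc2ccoc2)OC1=O
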